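The data were generated by integration on assumed constants; scatter was added.

Follow the target first: in these runs its readings climb early and then fall, so ask where it ends before asking how high it gets.

| flask | substrate | catalyst | remark | time |
|---|---|---|---|---|
| south | 0.035 M | 0.5 mol% | run made earlier |  |
| west | 0.055 M | 0.5 mol% | run made earlier |  |
| east | 0.025 M | 1 mol% | run made earlier |  |
| flask | 0.025 M | 0.5 mol% |  | 10 h |

- south (time / h: target / %): 0.167: 14; 0.333: 18; 0.667: 23; 1.33: 17; 3.00: 9; 6.00: 4
- west (time / h: target / %): 0.167: 20; 0.333: 28; 0.667: 25; 1.33: 18; 3.00: 10; 6.00: 5
- east (time / h: target / %): 0.167: 20; 0.417: 32; 1.00: 21; 2.50: 7; 6.00: 7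

(readings scatter by 2 percentage points)

- time, not beyond 10 h, at which the flask holds most target
- the amount of target, in percent of the substrate charged, at that time
- earliest time at which at least nineteen twentieths of that best amount are there
- latest time at which they still are



Read the last line of each table. At 6.00 h the target stands at 4%, 5% and 7% of the charge, a spread of 3 percentage points against a scatter of 2 points per reading, with catalyst concentrations of 0.175 mM, 0.275 mM and 0.250 mM. So take their mean, 5.33%, as a reading of the floor: the fraction of the charge that stands as target once a flask has stopped changing.

Expect the flask to approach this floor by 10 h. But the south run reads 23% at 0.667 h, higher than the floor, so look for the best early, under kinetic rather than thermodynamic control. The flask has less catalyst, 0.125 mM, than any run, so my own reckoning gives a direction and no number: a peak later and lower than south's.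

The forecast says 21% at 0.87 h, with a window from 0.59 h to 1.29 h, holding that “peak time scales inversely with absolute catalyst concentration”.

The flask gives 19.0% at 0.730 h, with a window from 0.497 h to 1.06 h.

    substrate + catalyst ⇌ target + catalyst, rate k1*[substrate]*[catalyst] forward; the back reaction follows from the equilibrium constant (K = 1.26, k = 1.81 L mol⁻¹ s⁻¹)
    target ⇌ isomer of the product (K = 18.0, k = 5.77 × 10⁻⁴ s⁻¹)

The forecast's best falls within the margin, but its peak time is late by a factor of 1.19. Set the floor of 5.33% beside the flask: at 10.0 h it holds 5.11% target and 90.7% isomer of the product. Now charge a neighbour with 1.2 mol% of catalyst, other charges held, and the floor again puts its target near 5.33% at 10.0 h. That neighbour peaks higher than the flask, at 28.6%, and ends with 5.06% target.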